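## Structural features

Gancaonin J (13) is a dihydrochalcone: two benzene rings joined by an open C(=O)–CH2–CH2 chain, with no further ring. Ring A is pentasubstituted, with the carbonyl at C1', hydroxyls at C2' and C4', 3-methylbut-2-enyl (prenyl) groups at C3' and C5' and one hydrogen at C6'; ring B is a para-hydroxyphenyl group on C-beta. There is no stereocentre, and both alkenes end in two identical methyl groups, so no configuration has to be set. The fragile parts are the two ortho-prenylphenol units, which close to 2,2-dimethylchromans under acid and take up electrophiles or hydrogen readily, and the oxidisable resorcinol core with its free phenols. The difficulty is control rather than size: two prenyl groups must sit exactly on the carbons flanking O4', and the saturated ketone bridge must be made without acid and without a reduction that has to tell an enone from the prenyl alkenes. The key step uses the C2' hydroxyl ortho to the carbonyl carbon: in the corresponding salicylaldehyde, the C2' phenoxide oxygen and the formyl C–H chelate rhodium, so the formyl C–H can add across a vinylarene and form the C(=O)–C-alpha bond directly at the ketone oxidation level. A second useful feature is that both prenyl groups are ortho to the same oxygen (O4'), so each can be delivered from that oxygen by a sigmatropic shift.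

## Logic of the disconnections

13 to 12. The bond cut is the ester C–O bond between O4 of ring B and an acetyl group. Ring B cannot travel as a free vinylphenol, which polymerises and competes for base, and an acetate comes off under mild base, the medium in which the ortho-prenylphenols of 13 are safe. The skeleton is not simplified, but the commercial alkene 11 becomes usable. The forward step must cleave an aryl ester without touching ketone or alkenes and must avoid strong acid in the work-up.

12 to 10 plus 11. The C(=O)–C-alpha bond is cut: one skeletal bond, no ring. The carbonyl carbon is ortho to O2', the retron for a phenoxide-directed hydroacylation. Two pieces of similar size result, and the bridge arises at the ketone oxidation level, so no enone has to be reduced beside the prenyl alkenes. The forward step must place rhodium on the terminal alkene carbon (linear ketone), react only at the vinyl group, and hold the acyl rhodium hydride against decarbonylation. Compound 10 is used with both hydroxyls free. O2'–H is the directing group. O4'–H is the more acidic and could in principle take up base or the acetyl group of 11, but it is flanked by two prenyl groups, the base is catalytic, and any acetyl exchange is erased in the step from 12 to 13. A protecting group at O4' would add steps and is held in reserve.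

10 to 8. The ring C5–CH2 bond is cut and reconnected as an O4–C(CH3)2 ether; an ortho-prenylphenol is the retron of an aromatic Claisen rearrangement of a 1,1-dimethylallyl ether. The gain is that a ring C–C bond is replaced by an easily made C–O bond. The site is forced, because C3 is occupied and the para position C1 is substituted. The forward step must be thermal and non-acidic.

8 to 7, and 7 to 6 plus 2. The vinyl group is traced to an ethynyl group, and the O4–C bond is cut. A tertiary allyl aryl ether cannot be made by direct alkylation, whereas the tertiary propargylic chloride 2 alkylates phenols under copper catalysis. The forward steps need O4 selectivity over the hydrogen-bonded O2 hydroxyl and a semihydrogenation that stops at the alkene and spares the prenyl alkene and the aldehyde. A one-step transfer of the tertiary allyl group from an allylic carbonate under zerovalent palladium would save the hydrogenations. However, an aryl ether whose phenoxide is conjugated to a formyl group can re-ionise on the metal and drift to the linear O-prenyl isomer, so this is kept as a reserve only.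

6 to 4, 4 to 3, and 3 to 1 plus 2. The same three operations serve for the C3 prenyl group: the ring C3–CH2 bond is cut back to the O4 ether, the alkene to the alkyne, and the ether to 1 and 2. The hydrogen-bonded salicylaldehyde unit gives the C3–C4 bond the higher double-bond character, which directs the shift to C3. The formyl group of 1 therefore does three jobs: it differentiates the two hydroxyls, steers the rearrangement, and later becomes the ketone carbon. Both starting materials are commercial.

## Other disconnections considered

Alternative 1: Ring A is cut at C1'–C2' and C5'–C6' and rebuilt by a Diels–Alder benzannulation.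
- **Forward step.** The β-keto ester A1, with one prenyl group on its α-carbon and one on its γ-carbon, would be silylated twice to the 1-methoxy-1,3-bis(trimethylsilyloxy)diene A2. Cycloaddition with the terminal ynone A3, loss of methanol and mild acidic hydrolysis of the aryl trimethylsilyl ethers would give A4; fluoride would then free ring B to give 13.
- **In favour.** Every substituent of ring A is fixed by the connectivity of two open-chain pieces, so no positional isomer can arise. The polarity match (nucleophilic C4 of A2, electrophilic β-carbon of A3) predicts the right orientation. The ketone is at the right oxidation level and no transition metal is needed.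
- **Against.** A2 is a tetrasubstituted ketene acetal at one end and a substituted enol ether at the other: crowded, hard to obtain in one geometry, hydrolytically labile and slow to reach the s-cis form. A3 can react as a simple Michael acceptor and stop at an open-chain adduct. The acidic work-up meets freshly formed ortho-prenylphenols. A1 and A3 each need several steps.
- **Comparison.** On structure the alternative is the better in regiocontrol on ring A, since the chosen plan relies on the course of two Claisen rearrangements. On the oxidation level of the bridge the two are equal. On mechanism the chosen key step has closer precedent on its substrate class. On step economy the alternative is expected to be no shorter, because both components must be built and a deprotection still follows.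

Alternative 2: The two ring-to-prenyl bonds C3'–CH2 and C5'–CH2 are cut.
- **Forward step.** The diiodide A5, with bridge and both rings in place, would be coupled twice with prenylboronic acid pinacol ester A6 under Pd(OAc)2, a bulky biarylphosphine and K3PO4 (Suzuki coupling) to give A7. The three methoxymethyl groups would then be removed to give 13.
- **In favour.** The prenyl groups enter last and both at once, so the sensitive alkenes see the fewest steps. This is better than the chosen plan, where they are carried from step 3 onward. The core is accessible by robust acylation chemistry, and the coupling is catalytic like the chosen key step (equal).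
- **Against.** The allyl boronate can transfer through either terminus, so linear versus 1,1-dimethylallyl selectivity must be enforced twice by the ligand, once at C3' between two ether oxygens. Selective iodination of ring A beside the ring B oxygen and etherification of the chelated O2' hydroxyl are further demands. Decisively, three methoxymethyl ethers must be cleaved by acid at the end, the conditions under which ortho-prenylphenols close to chromans; the chosen plan ends in mild base.
- **Comparison.** Halogenation, protection, coupling and deprotection, on top of making the core, are estimated at no fewer steps than the chosen plan.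

Alternative 3: The ring-to-carbonyl bond C1'–C(=O) is cut.
- **Forward step.** The resorcinol A8, with prenyl groups at C2 and C4, would be acylated at its less hindered oxygen and silylated at the other to give ester A9. Irradiation would cleave the aryl O–acyl bond homolytically, and the caged acyl and phenoxyl radicals would recombine at the only free ortho carbon (photo-Fries rearrangement) to give A10. Fluoride would then release 13.
- **In favour.** No reagent and no acid are needed, and the ketone level is reached directly (equal to the chosen plan). The migration site is dictated by the substitution pattern, since the other ortho position and the para position are occupied; in certainty of regiochemistry at this step it is equal or better.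
- **Against.** A8 lacks the formyl group that in the chosen plan differentiates the hydroxyls and steers both Claisen steps, so its regiocontrolled synthesis and the differentiation of its oxygens are harder than the synthesis of 10. Radical-pair escape leads to phenol and decarbonylation products. The prenyl groups offer allylic hydrogens and alkenes to the radicals. The ortho-hydroxy ketone formed absorbs the same light and screens the reaction, and dilute photolysis scales poorly.
- **Comparison.** Step economy is estimated as equal at best, since A8 needs its own prenylation sequence plus two selective O-functionalisations, and a desilylation replaces the deacetylation.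

Key step: step 7

Remarks on the chemistry:
- Ring A carries primed locants (C1' bears the carbonyl) and ring B unprimed ones. In the benzaldehyde intermediates the formyl-bearing carbon is C1, so C2 to C5 of the aldehyde become C2' to C5'.
- Step 3 is drawn for migration to C3. Material that migrates to C5 would be carried through steps 4 to 6 unchanged, which then place the second prenyl group at C3 and reach the same 10.
- Compounds 1, 2 and 11 are taken as purchasable.

## Route

Step 1
Reactants: 1 2,4-dihydroxybenzaldehyde; 2 3-chloro-3-methylbut-1-yne
Product: 3 2-hydroxy-4-[(2-methylbut-3-yn-2-yl)oxy]benzaldehyde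
Conditions: 2 (1.5 equiv), K2CO3 (1.5 equiv), KI (cat.), CuI (cat.), acetone, reflux
Reagents that add atoms: none
Why: Copper-assisted propargylic O-alkylation (Williamson-type etherification) of the more acidic, unchelated 4-hydroxyl; the 2-hydroxyl is tied in a hydrogen bond to the formyl oxygen and should stay free.

Step 2
Reactants: 3 2-hydroxy-4-[(2-methylbut-3-yn-2-yl)oxy]benzaldehyde
Product: 4 2-hydroxy-4-[(2-methylbut-3-en-2-yl)oxy]benzaldehyde
Conditions: H2 (1 atm), Pd/CaCO3 poisoned with Pb(OAc)2, quinoline, EtOAc, rt
Reagents that add atoms: none
Why: Semihydrogenation of a terminal alkyne on lead-poisoned palladium should stop at the vinyl group, because the alkyne binds more strongly than the alkene; aldehyde and aryl ether are inert under these conditions.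

Step 3
Reactants: 4 2-hydroxy-4-[(2-methylbut-3-en-2-yl)oxy]benzaldehyde
Product: 6 2,4-dihydroxy-3-(3-methylbut-2-en-1-yl)benzaldehyde, via ortho-dienone 5 (not isolated)
Conditions: PhNEt2, 160 °C, Ar
Reagents that add atoms: none
Why: Aromatic Claisen rearrangement ([3,3] shift) delivers the terminal CH2 of the 1,1-dimethylallyl ether to C3, whose bond to C4 has the higher double-bond character in the hydrogen-bonded salicylaldehyde; dienone 5 tautomerises to the phenol, and the basic amine solvent suppresses acid-promoted ring closure of the ortho-prenylphenol.

Step 4
Reactants: 6 2,4-dihydroxy-3-(3-methylbut-2-en-1-yl)benzaldehyde; 2 3-chloro-3-methylbut-1-yne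
Product: 7 2-hydroxy-3-(3-methylbut-2-en-1-yl)-4-[(2-methylbut-3-yn-2-yl)oxy]benzaldehyde
Conditions: 2 (2 equiv), K2CO3 (1.5 equiv), KI (cat.), CuI (cat.), acetone, reflux
Reagents that add atoms: none
Why: Same copper-assisted propargylic etherification as step 1; the 4-hydroxyl, although now next to a prenyl group, remains more acidic and more nucleophilic than the chelated 2-hydroxyl.

Step 5
Reactants: 7 2-hydroxy-3-(3-methylbut-2-en-1-yl)-4-[(2-methylbut-3-yn-2-yl)oxy]benzaldehyde
Product: 8 2-hydroxy-3-(3-methylbut-2-en-1-yl)-4-[(2-methylbut-3-en-2-yl)oxy]benzaldehyde
Conditions: H2 (1 atm), Pd/CaCO3 poisoned with Pb(OAc)2, quinoline, EtOAc, rt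
Reagents that add atoms: none
Why: Semihydrogenation of the terminal alkyne as in step 2; the trisubstituted prenyl alkene is too hindered to be reduced on the poisoned catalyst.

Step 6
Reactants: 8 2-hydroxy-3-(3-methylbut-2-en-1-yl)-4-[(2-methylbut-3-en-2-yl)oxy]benzaldehyde
Product: 10 2,4-dihydroxy-3,5-bis(3-methylbut-2-en-1-yl)benzaldehyde, via ortho-dienone 9 (not isolated)
Conditions: PhNEt2, 160 °C, Ar
Reagents that add atoms: none
Why: Aromatic Claisen rearrangement to C5, the only unsubstituted ortho position (C3 carries a prenyl group and the para position C1 the formyl group); dienone 9 tautomerises to the phenol.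

Step 7
Reactants: 10 2,4-dihydroxy-3,5-bis(3-methylbut-2-en-1-yl)benzaldehyde; 11 4-ethenylphenyl acetate (4-acetoxystyrene)
Product: 12 4-{3-[2,4-dihydroxy-3,5-bis(3-methylbut-2-en-1-yl)phenyl]-3-oxopropyl}phenyl acetate (Gancaonin J 4-O-acetate)
Conditions: 11 (2 equiv), [Rh(cod)Cl]2 (2.5 mol%), dppf (6 mol%), Na2CO3 (10 mol%), toluene, 100 °C, Ar
Reagents that add atoms: none
Why: Chloride–phenoxide exchange at monovalent rhodium, with Na2CO3 as catalytic base, binds the metal to O2' of 10, and oxidative addition of the neighbouring formyl C–H gives a five-membered O,C-chelated acyl hydride of trivalent rhodium in which the occupied coordination site slows CO extrusion (decarbonylation). The vinyl group of 11 coordinates and inserts into Rh–H with hydride going to the benzylic carbon and rhodium to the terminal carbon, and C–C reductive elimination of acyl and alkyl forms the C(=O)–C-alpha bond of 12 and returns monovalent rhodium. The closest known reaction type is the phenoxide-directed, rhodium-catalysed intermolecular hydroacylation of alkenes and alkynes with salicylaldehydes, applied here to a more substituted aldehyde. No ring is closed and no stereocentre is formed, so the step has only to be regioselective and chemoselective. Linear rather than branched addition is needed: the large bite angle of dppf and the crowding of the chelated acyl rhodium by the C3' prenyl group disfavour rhodium at the secondary benzylic carbon. Only the vinyl group may react: the two prenyl alkenes are trisubstituted and too hindered to insert. The free O4' hydroxyl, flanked by two prenyl groups, is a poor ligand and a poor acyl acceptor, the base is catalytic and nearly insoluble in toluene, and any acetyl exchange between phenols would be erased in step 8.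

Step 8
Reactants: 12 4-{3-[2,4-dihydroxy-3,5-bis(3-methylbut-2-en-1-yl)phenyl]-3-oxopropyl}phenyl acetate
Product: 13 Gancaonin J, 1-[2,4-dihydroxy-3,5-bis(3-methylbut-2-en-1-yl)phenyl]-3-(4-hydroxyphenyl)propan-1-one
Conditions: K2CO3 (0.3 equiv), MeOH, 0 °C to rt; aq. NH4Cl work-up
Reagents that add atoms: none
Why: Base-catalysed transesterification (methanolysis) of an aryl acetate, whose phenoxide is a good leaving group; ketone and prenyl alkenes are inert to carbonate in methanol, and the near-neutral work-up avoids acid-promoted chroman formation.

## Compound list

1 | 2,4-dihydroxybenzaldehyde | O=Cc1ccc(O)cc1O | starting material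
2 | 3-chloro-3-methylbut-1-yne | C#CC(C)(C)Cl | starting material
3 | 2-hydroxy-4-[(2-methylbut-3-yn-2-yl)oxy]benzaldehyde | O=Cc1ccc(OC(C)(C)C#C)cc1O | intermediate
4 | 2-hydroxy-4-[(2-methylbut-3-en-2-yl)oxy]benzaldehyde | O=Cc1ccc(OC(C)(C)C=C)cc1O | intermediate
5 | 2-hydroxy-3-(3-methylbut-2-en-1-yl)-4-oxocyclohexa-1,5-diene-1-carbaldehyde (ortho-dienone, racemic, not isolated) | O=CC1=C(O)C(CC=C(C)C)C(=O)C=C1 | intermediate
6 | 2,4-dihydroxy-3-(3-methylbut-2-en-1-yl)benzaldehyde | O=Cc1ccc(O)c(CC=C(C)C)c1O | intermediate
7 | 2-hydroxy-3-(3-methylbut-2-en-1-yl)-4-[(2-methylbut-3-yn-2-yl)oxy]benzaldehyde | O=Cc1ccc(OC(C)(C)C#C)c(CC=C(C)C)c1O | intermediate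
8 | 2-hydroxy-3-(3-methylbut-2-en-1-yl)-4-[(2-methylbut-3-en-2-yl)oxy]benzaldehyde | O=Cc1ccc(OC(C)(C)C=C)c(CC=C(C)C)c1O | intermediate
9 | 6-hydroxy-3,5-bis(3-methylbut-2-en-1-yl)-4-oxocyclohexa-1,5-diene-1-carbaldehyde (ortho-dienone, racemic, not isolated) | O=CC1=CC(CC=C(C)C)C(=O)C(CC=C(C)C)=C1O | intermediate
10 | 2,4-dihydroxy-3,5-bis(3-methylbut-2-en-1-yl)benzaldehyde | CC(C)=CCc1cc(C=O)c(O)c(CC=C(C)C)c1O | intermediate
11 | 4-ethenylphenyl acetate (4-acetoxystyrene) | C=Cc1ccc(OC(C)=O)cc1 | starting material
12 | 4-{3-[2,4-dihydroxy-3,5-bis(3-methylbut-2-en-1-yl)phenyl]-3-oxopropyl}phenyl acetate (Gancaonin J 4-O-acetate) | CC(C)=CCc1cc(C(=O)CCc2ccc(OC(C)=O)cc2)c(O)c(CC=C(C)C)c1O | intermediate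
13 | Gancaonin J, 1-[2,4-dihydroxy-3,5-bis(3-methylbut-2-en-1-yl)phenyl]-3-(4-hydroxyphenyl)propan-1-one | CC(C)=CCc1cc(C(=O)CCc2ccc(O)cc2)c(O)c(CC=C(C)C)c1O | target

## Step count and least certain steps

Total step count: 8. Longest linear sequence: 8 steps (1 to 13); 2 and 11 are bought and enter directly.

**Step 7 (key step).**
- Most likely to go wrong: alkene insertion with the opposite regiochemistry, placing rhodium on the benzylic carbon, where it is stabilised as a benzylic complex, and leading to the branched ketone. Also possible are decarbonylation of the acyl rhodium hydride if the crowded C2' phenoxide chelates poorly, acetyl transfer from 11 to a phenoxide followed by polymerisation of the freed vinylphenol, and slow turnover through binding of the product's ortho-hydroxy ketone to the metal.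
- Fallback (polar addition then oxidation, from 10, returning at 13 and bypassing 12): commercial 4-(2-bromoethyl)phenol is silylated (i-Pr3SiCl, imidazole, DMF) to [4-(2-bromoethyl)phenoxy]tri(propan-2-yl)silane F1. Magnesium in THF converts this into the Grignard reagent {2-[4-({tri(propan-2-yl)silyl}oxy)phenyl]ethyl}magnesium bromide F2. About 3.5 equiv of F2 (two are consumed by the phenols) should add to the formyl group of 10 at 0 °C to rt and, after NH4Cl, give racemic 4-[1-hydroxy-3-(4-{[tri(propan-2-yl)silyl]oxy}phenyl)propyl]-2,6-bis(3-methylbut-2-en-1-yl)benzene-1,3-diol F3. MnO2 in CH2Cl2 should oxidise the benzylic carbinol to 1-[2,4-dihydroxy-3,5-bis(3-methylbut-2-en-1-yl)phenyl]-3-(4-{[tri(propan-2-yl)silyl]oxy}phenyl)propan-1-one F4. Bu4NF buffered with AcOH in THF at 0 °C then removes the silyl group to give 13.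

**Step 4.**
- Most likely to go wrong: slow etherification at the 4-hydroxyl now flanked by a prenyl group, with loss of 2 by elimination and some alkylation at the 2-hydroxyl.
- Fallback (from 6, returning at 8 and bypassing 7 and step 5): tert-butyl 2-methylbut-3-en-2-yl carbonate F5 (from 2-methylbut-3-en-2-ol, n-BuLi and Boc2O) with Pd(PPh3)4 in THF at 0 °C. This Tsuji–Trost O-allylation attacks the more substituted allyl terminus under kinetic control and should give 8 directly. It must be stopped early, before the ether re-ionises.

**Step 6.**
- Most likely to go wrong: thermal fragmentation of the tertiary allyl aryl ether with loss of isoprene; migration toward the occupied C3 followed by a Cope shift to C1 and loss of the formyl group; and thermal closure of the new ortho-prenylphenol onto its alkene.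
- Fallback (from 6, returning at 10 and bypassing 7 and 8): Friedel–Crafts prenylation with 2-methylbut-3-en-2-ol and BF3·OEt2 in dioxane at rt, kept short. C5 is the only ring carbon activated by both oxygens (ortho to O4, para to O2), so 10 should form directly; no new compound arises (F0).

**Step 3.**
- Most likely to go wrong: the same fragmentation as in step 6, and division of the shift between C3 and C5. The latter is harmless for the end result but complicates purification.
- Fallback (from 1, returning at 6 and bypassing 3 and 4): direct nuclear C-prenylation of the phenoxide of 1 with prenyl bromide in aqueous KOH at 0 °C to rt. The carbon between the two oxygens is the most nucleophilic site, and 6 should form without a sigmatropic step; no new compound arises (F0).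

## Further compounds

F1 | step 7 | [4-(2-bromoethyl)phenoxy]tri(propan-2-yl)silane | BrCCc1ccc(O[Si](C(C)C)(C(C)C)C(C)C)cc1
F2 | step 7 | {2-[4-({tri(propan-2-yl)silyl}oxy)phenyl]ethyl}magnesium bromide | Br[Mg]CCc1ccc(O[Si](C(C)C)(C(C)C)C(C)C)cc1
F3 | step 7 | 4-[1-hydroxy-3-(4-{[tri(propan-2-yl)silyl]oxy}phenyl)propyl]-2,6-bis(3-methylbut-2-en-1-yl)benzene-1,3-diol (racemic) | CC(C)=CCc1cc(C(O)CCc2ccc(O[Si](C(C)C)(C(C)C)C(C)C)cc2)c(O)c(CC=C(C)C)c1O
F4 | step 7 | 1-[2,4-dihydroxy-3,5-bis(3-methylbut-2-en-1-yl)phenyl]-3-(4-{[tri(propan-2-yl)silyl]oxy}phenyl)propan-1-one | CC(C)=CCc1cc(C(=O)CCc2ccc(O[Si](C(C)C)(C(C)C)C(C)C)cc2)c(O)c(CC=C(C)C)c1O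
F5 | step 4 | tert-butyl 2-methylbut-3-en-2-yl carbonate | C=CC(C)(C)OC(=O)OC(C)(C)C
F0 | step 6 | none | none
F0 | step 3 | none | none
A1 | alternative 1 | methyl 7-methyl-2-(3-methylbut-2-en-1-yl)-3-oxooct-6-enoate (racemic) | COC(=O)C(CC=C(C)C)C(=O)CCC=C(C)C
A2 | alternative 1 | 1-methoxy-7-methyl-2-(3-methylbut-2-en-1-yl)-1,3-bis(trimethylsilyloxy)octa-1,3,6-triene (double-bond geometry not defined) | COC(O[Si](C)(C)C)=C(CC=C(C)C)C(O[Si](C)(C)C)=CCC=C(C)C
A3 | alternative 1 | 5-{4-[(tert-butyldimethylsilyl)oxy]phenyl}pent-1-yn-3-one | C#CC(=O)CCc1ccc(O[Si](C)(C)C(C)(C)C)cc1
A4 | alternative 1 | Gancaonin J 4-O-tert-butyldimethylsilyl ether | CC(C)=CCc1cc(C(=O)CCc2ccc(O[Si](C)(C)C(C)(C)C)cc2)c(O)c(CC=C(C)C)c1O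
A5 | alternative 2 | 1-[3,5-diiodo-2,4-bis(methoxymethoxy)phenyl]-3-[4-(methoxymethoxy)phenyl]propan-1-one | COCOc1ccc(CCC(=O)c2cc(I)c(OCOC)c(I)c2OCOC)cc1
A6 | alternative 2 | 4,4,5,5-tetramethyl-2-(3-methylbut-2-en-1-yl)-1,3,2-dioxaborolane (prenylboronic acid pinacol ester) | CC(C)=CCB1OC(C)(C)C(C)(C)O1
A7 | alternative 2 | Gancaonin J tris(methoxymethyl) ether | COCOc1ccc(CCC(=O)c2cc(CC=C(C)C)c(OCOC)c(CC=C(C)C)c2OCOC)cc1
A8 | alternative 3 | 2,4-bis(3-methylbut-2-en-1-yl)benzene-1,3-diol | CC(C)=CCc1ccc(O)c(CC=C(C)C)c1O
A9 | alternative 3 | 3-[(tert-butyldimethylsilyl)oxy]-2,4-bis(3-methylbut-2-en-1-yl)phenyl 3-{4-[(tert-butyldimethylsilyl)oxy]phenyl}propanoate | CC(C)=CCc1ccc(OC(=O)CCc2ccc(O[Si](C)(C)C(C)(C)C)cc2)c(CC=C(C)C)c1O[Si](C)(C)C(C)(C)C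
A10 | alternative 3 | Gancaonin J 4,4'-bis(tert-butyldimethylsilyl) ether | CC(C)=CCc1cc(C(=O)CCc2ccc(O[Si](C)(C)C(C)(C)C)cc2)c(O)c(CC=C(C)C)c1O[Si](C)(C)C(C)(C)C
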